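## Structural features

The target is a single cyclohexene ring (C1–C6, with C5=C6) carrying one exocyclic carbon, C7, as a benzoyloxymethyl group on C1. C1 to C4 are four contiguous oxygenated stereocentres. C1 is a quaternary carbinol (OH β, C7 α), the C2 hydroxyl is cis to the C1 hydroxyl, the C3 benzoate is trans to the C2 hydroxyl, and the C4 hydroxyl is trans to the C3 ester. In the half-chair this places the C2, C3 and C4 oxygens and C7 pseudo-equatorial and only the C1 hydroxyl pseudo-axial. Five oxygens must be told apart so that only O3 and O7 are acylated, and the O3 benzoate sits between two free hydroxyls, so base-induced acyl migration is a constant threat. The C1 hydroxyl (tertiary) and the C4 hydroxyl (secondary) are both allylic, so strong acid can ionise them and a double dehydration would aromatise the ring. The real difficulty is the quaternary centre C1 in the correct relation to C2, together with the oxygen differentiation, not the ring itself. The key step exploits the fact that C4 is a secondary allylic carbinol directly attached to the cis C5=C6 bond. The C4–C5 bond is therefore the retron of an alkenyl-metal addition to an aldehyde, with C5 as the iodine-bearing carbon of a Z-iodoalkene and C4 as the aldehyde carbon.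

## Logic of the disconnections

17 to 16. The two ketal C–O bonds at O1 and O2 are cut last. Both benzoates are then already in place at the end, so no acylation has to discriminate among five oxygens. The forward step must hydrolyse a ketal without moving the O3 ester and without ionising the tertiary allylic C1–O bond.

16 to 13. The C4–C5 bond is cut. C4 is an allylic carbinol next to a cis alkene, so the bond maps onto an alkenylchromium addition to an aldehyde. The carbocycle opens to an acyclic, sugar-like chain in which C1, C2 and C3 are already set. The forward step needs a Z-iodoalkene, a free aldehyde, both chains cis on the dioxolane, and facial control at C4. Carrying the C3 oxygen as its benzoate already in 13 reduces the end game to one step. The price is an α-benzoyloxy aldehyde, which the neutral chromium conditions are expected to tolerate.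

13 to 11. The aldehyde carbon C4 is reconnected to one extra carbon as a terminal 1,2-diol masked as its acetonide, so the forward step cuts that glycol C–C bond. The labile aldehyde then appears only immediately before the cyclisation, and no separate protecting group for a primary alcohol is needed. The forward step must open the terminal ketal and leave the internal, fully substituted one alone.

11 to 10 to 8. The C5–I bond and the two cis C–H bonds of the alkene are removed, leading back to a terminal alkyne. Syn reduction of a 1-iodoalkyne is a dependable source of Z geometry. Electrophilic iodine and silver are used, so the aldehyde must not be masked as a sulfur acetal at this stage, which is one reason for the ketal mask above. The reduction must stop at the alkene.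

8 to 6. The two ester C–O bonds are cut together. The only free hydroxyls in 6 are exactly O7 and O3 of the target, so one exhaustive benzoylation places both esters without any selectivity problem.

6 to 3. The C5–C6 bond (the alkyne) is cut, which returns C6 to the aldehyde carbon of a furanose lactol. One-carbon homologation of the lactol also releases the ring oxygen as the free O3 hydroxyl. The α-carbon is quaternary, so the basic conditions cannot epimerise it.

3 to 1 and 2. The C1–C7 bond is cut. The quaternary carbinol arises by hydroxymethylation of the α-carbon of a 2,3-O-isopropylidene aldose. The cis-fused ketal forces the new CH2OH into the place of the former hydrogen, so C1 is set by the substrate, and C2 and C3 come unchanged from the sugar. This was preferred to adding an alkynyl metal to an acyclic α-alkoxy ketone, which would need anti-chelation selectivity that such additions do not give reliably. In 1, the two carbons beyond C4 are already the terminal acetonide needed above.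

## Other disconnections considered

Alternative 1: The cut removes the C1–O and C2–O bonds and traces the ring to the arene bromobenzene A2. In the forward key step, whole-cell oxidation with toluene dioxygenase adds O2 across two adjacent carbons of A2 and gives (1S,2S)-3-bromocyclohexa-3,5-diene-1,2-diol A1. The carbinol carbon next to the brominated carbon becomes C1, its neighbour C2, the unsubstituted alkene C3/C4 and the bromoalkene C5=C6.
- In its favour: one operation from an achiral arene gives all six ring carbons, the cis C1/C2 oxygens in the correct absolute sense, a latent C5=C6 bond and an alkene ready for trans-oxygenation. In ring construction, and in the number of ring C–C bonds to be made (none), it is better than the chosen plan.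
- Against it: C1 of A1 is a secondary carbinol. O1 must be told from O2 and oxidised to the ketone, which erases one of the two enzymatically set centres. C7 must then be added as a hydroxymethyl anion equivalent anti to the C2 oxygen.
- Further drawbacks: the benzoate belongs on C3, whereas a vinyl epoxide from A1 opens preferentially at allylic C4. The bromine must be removed reductively, and A1 dimerises and aromatises easily.
- Comparison: on structure, A1 lacks C7 and the quaternary centre, which the chosen plan installs in its first step without an oxidation-state detour. On mechanism, enzymatic absolute control is the equal of the chiral pool, but C1, C3 and C4 would each need a separate relayed step, against one (C4) in the chosen plan. On step economy it is expected to be comparable or somewhat longer.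

Alternative 2: The cut is the C2–C3 bond. In the forward key step, the enol(ate) at the benzoyloxymethyl carbon (C3) of the open-chain keto aldehyde (2S,3Z)-6-(benzoyloxy)-2-(benzoyloxymethyl)-5-oxo-2-(triethylsilyloxy)hex-3-enal A4 adds to its neopentyl aldehyde (C2) and gives the cyclic aldol 3-O-benzoyl-1-(benzoyloxymethyl)-1-O-triethylsilyl-4-oxocyclohex-5-ene-1,2,3-triol A3.
- In its favour: the ring and two stereocentres (C2, C3) form together, which is better than the chosen key step (one stereocentre). Both benzoates and the C4 oxygen are already present, and the end game (ketone reduction, desilylation) is as short as that of the chosen plan.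
- Against it: the reaction is reversible and base-mediated. The new C2 alkoxide sits next to the C3 ester, so acyl transfer is likely, and A3 is a β-hydroxy ketone that can dehydrate and then aromatise by loss of silanol.
- Further drawbacks: one of four possible diastereomers is needed, with only the quaternary centre to guide it. The Z-enone in A4 can isomerise, and A4 needs its own enantioselective synthesis of the quaternary α-silyloxy aldehyde.
- Comparison: on structure it creates more in the key step. On mechanism the irreversible, neutral chromium addition is safer than an aldol that can revert, migrate or eliminate. On step economy it could match the chosen plan only if A4 were available in about four steps, which is doubtful.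

Alternative 3: The cut is the C1–C6 bond. In the forward key step, the enolate of the dichloromethyl ketone of the acyclic 1,5-diketone A6 (made from D-glucose A7) attacks the C1 ketone and gives 2,4-di-O-benzyl-1-C-(benzyloxymethyl)-6,6-dichloro-3-O-(4-methoxybenzyl)-5-oxocyclohexane-1,2,3,4-tetrol A5.
- In its favour: this carbocyclisation type is well precedented for hexose-derived dicarbonyls. C2, C3 and C4 come from the cheap hexose A7, which equals the chosen plan in use of the chiral pool. The quaternary carbinol is formed in the ring-closing step itself, with the tertiary hydroxyl cis to the C2 oxygen, which is a point in which it is better.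
- Against it: A5 has the wrong oxidation pattern. The C5 carbonyl and both chlorines must be converted into the C5=C6 alkene (reduction, dechlorination, regioselective elimination).
- Further drawbacks: three benzyl ethers must be removed without hydrogenation of the ring alkene, and benzoates must then be placed on O7 and O3 only.
- Comparison: on structure it reaches the quaternary centre elegantly but overshoots in functionality. On mechanism the aldol is reliable. On step economy it is clearly longer (well over a dozen steps) than the eight steps proposed here.

Key step: step 7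

Remark: lactol 3 is expected as an anomeric mixture, so its anomeric carbon is left without configuration; this centre is destroyed in step 2.

## Route

Step 1
Reactants: 1 2,3:5,6-di-O-isopropylidene-α-D-mannofuranose; 2 formaldehyde
Product: 3 2-C-(hydroxymethyl)-2,3:5,6-di-O-isopropylidene-D-mannofuranose
Conditions: 37% aq. HCHO (excess), K2CO3, MeOH, 65 °C
Reagents that add atoms: formaldehyde, C=O
Why: Crossed aldol hydroxymethylation of the open-chain aldehyde form of a 2,3-O-isopropylidene aldose, known for this lactol class; formaldehyde attacks the C2 enolate on the dioxolane face opposite the C4 side chain, so CH2OH replaces H-2 with the oxygen and C1 unchanged, which sets the quaternary centre (target C1). Re-closure to the cis-fused furanose lactol shields the adduct from crossed Cannizzaro reduction.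

Step 2
Reactants: 3 2-C-(hydroxymethyl)-2,3:5,6-di-O-isopropylidene-D-mannofuranose; 4 dimethyl (1-diazo-2-oxopropyl)phosphonate
Product: 6 1,2-dideoxy-3-C-(hydroxymethyl)-3,4:6,7-di-O-isopropylidene-D-manno-hept-1-ynitol, via aldehydo tautomer 5 (not isolated)
Conditions: K2CO3, MeOH, 23 → 50 °C
Reagents that add atoms: dimethyl (1-diazo-2-oxopropyl)phosphonate, CC(=O)C(=[N+]=[N-])P(=O)(OC)OC
Why: Seyferth–Gilbert homologation in the Ohira–Bestmann form, known for furanose lactols: methanolysis of 4 releases the diazomethylphosphonate anion, which adds to aldehyde 5 (in equilibrium with 3) and gives the terminal alkyne after loss of phosphate and N2. The α-carbon is quaternary and cannot epimerise, and opening the lactol frees the hydroxyl that becomes O3 of the target.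

Step 3
Reactants: 6 1,2-dideoxy-3-C-(hydroxymethyl)-3,4:6,7-di-O-isopropylidene-D-manno-hept-1-ynitol; 7 benzoyl chloride
Product: 8 5-O-benzoyl-3-C-(benzoyloxymethyl)-1,2-dideoxy-3,4:6,7-di-O-isopropylidene-D-manno-hept-1-ynitol
Conditions: BzCl (3 equiv), pyridine, DMAP (cat.), CH2Cl2, 0 → 23 °C
Reagents that add atoms: benzoyl chloride, O=C(Cl)c1ccccc1
Why: Pyridine/DMAP-catalysed esterification; the two free hydroxyls of 6 are exactly O7 and O3 of the target, so exhaustive benzoylation needs no selectivity and touches no stereocentre.

Step 4
Reactants: 8 5-O-benzoyl-3-C-(benzoyloxymethyl)-1,2-dideoxy-3,4:6,7-di-O-isopropylidene-D-manno-hept-1-ynitol; 9 N-iodosuccinimide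
Product: 10 5-O-benzoyl-3-C-(benzoyloxymethyl)-1,2-dideoxy-1-iodo-3,4:6,7-di-O-isopropylidene-D-manno-hept-1-ynitol
Conditions: NIS, AgNO3 (cat.), acetone, 23 °C, dark
Reagents that add atoms: N-iodosuccinimide, O=C1CCC(=O)N1I
Why: Silver-catalysed C–H iodination of a terminal alkyne, a standard neutral reaction; esters and ketals are inert and the molecule contains no sulfur or other soft nucleophile that electrophilic iodine or silver would attack.

Step 5
Reactants: 10 5-O-benzoyl-3-C-(benzoyloxymethyl)-1,2-dideoxy-1-iodo-3,4:6,7-di-O-isopropylidene-D-manno-hept-1-ynitol
Product: 11 (Z)-5-O-benzoyl-3-C-(benzoyloxymethyl)-1,2-dideoxy-1-iodo-3,4:6,7-di-O-isopropylidene-D-manno-hept-1-enitol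
Conditions: 2-nitrobenzenesulfonohydrazide (excess, portionwise), Et3N, THF/i-PrOH, 23 °C
Reagents that add atoms: none
Why: Diimide semi-reduction of a 1-iodoalkyne, a known route to Z-iodoalkenes: diimide formed from the sulfonohydrazide transfers two hydrogens in a concerted syn fashion, placing iodine cis to the quaternary carbon. The C–I bond and esters are not reduced, and the electron-poor iodoalkene reacts more slowly than the alkyne.

Step 6
Reactants: 11 (Z)-5-O-benzoyl-3-C-(benzoyloxymethyl)-1,2-dideoxy-1-iodo-3,4:6,7-di-O-isopropylidene-D-manno-hept-1-enitol
Product: 13 2,5-di-O-benzoyl-4-C-[(Z)-2-iodoethenyl]-3,4-O-isopropylidene-aldehydo-L-xylose, via terminal diol 12 (not isolated)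
Conditions: H5IO6 (1.5 equiv), EtOAc, 0 → 23 °C; used crude
Reagents that add atoms: none
Why: One-pot hydrolysis of the terminal dioxolane and Malaprade cleavage of the liberated 1,2-diol, a known use of periodic acid on terminal isopropylidene acetals; the less substituted terminal ketal opens faster than the fully substituted internal one. Diol 12 is cleaved as it forms, so a benzoyl shift from O5 to O6 cannot compete, and no stereocentre is affected.

Step 7
Reactants: 13 2,5-di-O-benzoyl-4-C-[(Z)-2-iodoethenyl]-3,4-O-isopropylidene-aldehydo-L-xylose
Product: 16 1α-benzoyloxymethyl-3α-benzoyloxy-1β,2β-isopropylidenedioxycyclohex-5-en-4β-ol, via alkenylchromium dichloride 14 (not isolated), via chromium alkoxide 15 (not isolated)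
Conditions: CrCl2 (6 equiv), NiCl2 (1 mol%), degassed DMSO, 23 °C, 0.01 M; aq. NH4Cl work-up
Reagents that add atoms: none
Why: CrCl2 reduces NiCl2 to zerovalent nickel, which inserts into the C–I bond of 13 with retention of the Z geometry; transmetalation to trivalent chromium gives 14 and the nickel is returned to the cycle by divalent chromium. The alkenyl–chromium bond then adds to the aldehyde through a closed four-centre arrangement in which chromium binds the carbonyl oxygen, giving alkoxide 15 and, after aqueous work-up, 16. The closest known reaction type is the intramolecular Nozaki–Hiyama–Kishi cyclisation of (Z)-iodoalkenyl aldehydes to cyclic allylic alcohols, as used for carbasugars. The one ring formed is the six-membered carbocycle, closed in the 6-exo-trig mode by the C4–C5 bond. The one new stereocentre, C4, is under substrate control: the cis-fused dioxolane fixes a half-chair in which the C2 oxygen and the C3 benzoate are pseudo-equatorial and the forming bond is anti to the C3–O bond, while the chromium-bound carbonyl oxygen lies in the plane of the alkenyl–chromium bond, that is pseudo-equatorial, so the C4 oxygen should emerge trans to the C3 ester (4β). The step needs chemoselectivity for the aldehyde over two benzoates and a ketal, and alkenylchromium reagents add only to aldehydes at this temperature. The medium is neutral, so the α-benzoyloxy aldehyde should not epimerise or eliminate and the ester should not shift to the chromium alkoxide. The cis relation of the iodoalkenyl group and the aldehyde chain on the dioxolane, set in step 1, holds the termini together, so moderate dilution suffices.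

Step 8
Reactants: 16 1α-benzoyloxymethyl-3α-benzoyloxy-1β,2β-isopropylidenedioxycyclohex-5-en-4β-ol
Product: 17 1α-benzoyloxymethyl-3α-benzoyloxycyclohex-5-ene-1β,2β,4β-triol
Conditions: TFA–H2O (9:1), CH2Cl2, 0 °C
Reagents that add atoms: none
Why: Acid-catalysed ketal hydrolysis through the 2-propyl oxocarbenium ion; cleavage occurs at the ketal carbon because a cation at C1 or C4 would be destabilised by the neighbouring oxygenated carbons. The low temperature and absence of base should keep the C3 benzoate in place.

## Compound list

1 | 2,3:5,6-di-O-isopropylidene-α-D-mannofuranose | O[C@H]1O[C@H]([C@H]2COC(C)(C)O2)[C@@H]3OC(C)(C)O[C@H]13 | starting material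
2 | formaldehyde (37% aqueous) | C=O | starting material
3 | 2-C-(hydroxymethyl)-2,3:5,6-di-O-isopropylidene-D-mannofuranose (anomeric mixture) | OC1O[C@H]([C@H]2COC(C)(C)O2)[C@@H]3OC(C)(C)O[C@]13CO | intermediate
4 | dimethyl (1-diazo-2-oxopropyl)phosphonate | CC(=O)C(=[N+]=[N-])P(=O)(OC)OC | starting material
5 | 2-C-(hydroxymethyl)-2,3:5,6-di-O-isopropylidene-aldehydo-D-mannose | CC1(C)OC[C@@H](O1)[C@@H](O)[C@H]1[C@](CO)(OC(C)(C)O1)C=O | intermediate (not isolated)
6 | 1,2-dideoxy-3-C-(hydroxymethyl)-3,4:6,7-di-O-isopropylidene-D-manno-hept-1-ynitol | CC1(C)OC[C@@H](O1)[C@@H](O)[C@H]1[C@](CO)(OC(C)(C)O1)C#C | intermediate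
7 | benzoyl chloride | O=C(Cl)c1ccccc1 | starting material
8 | 5-O-benzoyl-3-C-(benzoyloxymethyl)-1,2-dideoxy-3,4:6,7-di-O-isopropylidene-D-manno-hept-1-ynitol | CC1(C)OC[C@@H](O1)[C@@H](OC(=O)c1ccccc1)[C@H]1[C@](COC(=O)c2ccccc2)(OC(C)(C)O1)C#C | intermediate
9 | N-iodosuccinimide | O=C1CCC(=O)N1I | starting material
10 | 5-O-benzoyl-3-C-(benzoyloxymethyl)-1,2-dideoxy-1-iodo-3,4:6,7-di-O-isopropylidene-D-manno-hept-1-ynitol | CC1(C)OC[C@@H](O1)[C@@H](OC(=O)c1ccccc1)[C@H]1[C@](COC(=O)c2ccccc2)(OC(C)(C)O1)C#CI | intermediate
11 | (Z)-5-O-benzoyl-3-C-(benzoyloxymethyl)-1,2-dideoxy-1-iodo-3,4:6,7-di-O-isopropylidene-D-manno-hept-1-enitol | CC1(C)OC[C@@H](O1)[C@@H](OC(=O)c1ccccc1)[C@H]1[C@](COC(=O)c2ccccc2)(OC(C)(C)O1)/C=C\I | intermediate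
12 | (Z)-5-O-benzoyl-3-C-(benzoyloxymethyl)-1,2-dideoxy-1-iodo-3,4-O-isopropylidene-D-manno-hept-1-enitol | OC[C@@H](O)[C@@H](OC(=O)c1ccccc1)[C@H]1[C@](COC(=O)c2ccccc2)(OC(C)(C)O1)/C=C\I | intermediate (not isolated)
13 | 2,5-di-O-benzoyl-4-C-[(Z)-2-iodoethenyl]-3,4-O-isopropylidene-aldehydo-L-xylose (pentose C1 to C5 = target C4, C3, C2, C1, C7) | O=C[C@@H](OC(=O)c1ccccc1)[C@H]1[C@](COC(=O)c2ccccc2)(OC(C)(C)O1)/C=C\I | intermediate
14 | alkenylchromium dichloride derived from 13 (CrCl2 in place of iodine) | O=C[C@@H](OC(=O)c1ccccc1)[C@H]1[C@](COC(=O)c2ccccc2)(OC(C)(C)O1)/C=C\[Cr](Cl)Cl | intermediate (not isolated)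
15 | chromium dichloride alkoxide of 16 (O4–CrCl2) | O=C(OC[C@@]12C=C[C@H](O[Cr](Cl)Cl)[C@@H](OC(=O)c3ccccc3)[C@@H]1OC(C)(C)O2)c1ccccc1 | intermediate (not isolated)
16 | 1α-benzoyloxymethyl-3α-benzoyloxy-1β,2β-isopropylidenedioxycyclohex-5-en-4β-ol | O=C(OC[C@@]12C=C[C@H](O)[C@@H](OC(=O)c3ccccc3)[C@@H]1OC(C)(C)O2)c1ccccc1 | intermediate
17 | 1α-benzoyloxymethyl-3α-benzoyloxycyclohex-5-ene-1β,2β,4β-triol, i.e. [(1S,2S,3R,4S)-3-(benzoyloxy)-1,2,4-trihydroxycyclohex-5-en-1-yl]methyl benzoate | O=C(OC[C@@]1(O)C=C[C@H](O)[C@@H](OC(=O)c2ccccc2)[C@@H]1O)c1ccccc1 | target

## Step count and least certain steps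

Total step count: 8. Longest linear sequence: 8 steps (1 to 17); the route is fully linear.

Step 7 (key step). The most likely failure is poor facial selectivity in the addition to the aldehyde. The preference for a pseudo-equatorial C4 oxygen rests on a conformational argument, and an α-acyloxy group offers little extra bias. A lesser risk is transfer of the C3 benzoate to the new alkoxide during work-up. The fallback sets the C4 centre by hydride reduction instead of C–C bond formation. It sets out from 16 as obtained in admixture with its C4 epimer, 1α-benzoyloxymethyl-3α-benzoyloxy-1β,2β-isopropylidenedioxycyclohex-5-en-4α-ol F1. Dess–Martin periodinane (NaHCO3, CH2Cl2, 0 °C) would converge both on 3α-benzoyloxy-1α-benzoyloxymethyl-1β,2β-isopropylidenedioxycyclohex-5-en-4-one F2. Luche reduction (NaBH4, CeCl3·7H2O, MeOH, −78 °C) should then deliver hydride axially, giving the pseudo-equatorial alcohol trans to the C3 ester, and the route is rejoined at 16.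

Step 2. The most likely failure is sluggish opening of the hindered lactol, with base-induced retro-aldol loss of formaldehyde from the free β-hydroxy aldehyde competing with the homologation. The fallback avoids the free hydroxymethyl group and the alkyne altogether. It sets out from 3, which is benzoylated at the primary hydroxyl (BzCl, 1.05 equiv, 2,4,6-collidine, CH2Cl2, −40 °C) to 2-C-(benzoyloxymethyl)-2,3:5,6-di-O-isopropylidene-D-mannofuranose F3. Stork–Zhao olefination of this lactol (Ph3P=CHI from (iodomethyl)triphenylphosphonium iodide and NaN(SiMe3)2, THF, −78 → 0 °C, excess ylide) should give (Z)-3-C-(benzoyloxymethyl)-1,2-dideoxy-1-iodo-3,4:6,7-di-O-isopropylidene-D-manno-hept-1-enitol F4. Benzoylation of the liberated hydroxyl (BzCl, pyridine, DMAP) rejoins the route at 11, bypassing 6, 8 and 10. A benzoyl shift between the two hydroxyls at the alkoxide stage would be harmless, because the last benzoylation fills whichever oxygen is free.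

Step 6. The most likely failure is loss of chemoselectivity under the acidic one-pot conditions: partial opening of the internal ketal, or degradation of the sensitive α-benzoyloxy aldehyde on prolonged exposure. The fallback separates the two events and makes the cleavage neutral and anhydrous. It sets out from 11, whose terminal ketal is hydrolysed selectively (Zn(NO3)2·6H2O, MeCN, 50 °C) to give isolated 12. Glycol cleavage with Pb(OAc)4 (K2CO3, CH2Cl2, 0 °C) and filtration then rejoin the route at 13. This fallback makes no compound outside the list (F0).

Step 8. The most likely failure is acid-induced ionisation at the allylic C1 or C4 oxygen (allylic transposition or elimination towards an arene), or benzoyl migration to a neighbouring hydroxyl during a slow hydrolysis. The fallback replaces hydrolysis by anhydrous transketalisation to sulfur at low temperature. It sets out from 16, which is treated with propane-1,3-dithiol and BF3·OEt2 (cat.) in CH2Cl2 at −40 °C, and it arrives directly at 17. This fallback makes no compound outside the list (F0).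

## Further compounds

F1 | step 7 | 1α-benzoyloxymethyl-3α-benzoyloxy-1β,2β-isopropylidenedioxycyclohex-5-en-4α-ol | O=C(OC[C@@]12C=C[C@@H](O)[C@@H](OC(=O)c3ccccc3)[C@@H]1OC(C)(C)O2)c1ccccc1
F2 | step 7 | 3α-benzoyloxy-1α-benzoyloxymethyl-1β,2β-isopropylidenedioxycyclohex-5-en-4-one | O=C(OC[C@@]12C=CC(=O)[C@@H](OC(=O)c3ccccc3)[C@@H]1OC(C)(C)O2)c1ccccc1
F3 | step 2 | 2-C-(benzoyloxymethyl)-2,3:5,6-di-O-isopropylidene-D-mannofuranose | OC1O[C@H]([C@H]2COC(C)(C)O2)[C@@H]3OC(C)(C)O[C@]13COC(=O)c1ccccc1
F4 | step 2 | (Z)-3-C-(benzoyloxymethyl)-1,2-dideoxy-1-iodo-3,4:6,7-di-O-isopropylidene-D-manno-hept-1-enitol | CC1(C)OC[C@@H](O1)[C@@H](O)[C@H]1[C@](COC(=O)c2ccccc2)(OC(C)(C)O1)/C=C\I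
F0 | step 6 | none | none
F0 | step 8 | none | none
A1 | alternative 1 | (1S,2S)-3-bromocyclohexa-3,5-diene-1,2-diol | [C@@H]1(O)C(Br)=CC=C[C@@H]1O
A2 | alternative 1 | bromobenzene | Brc1ccccc1
A3 | alternative 2 | 3-O-benzoyl-1-(benzoyloxymethyl)-1-O-triethylsilyl-4-oxocyclohex-5-ene-1,2,3-triol | O=C(OC[C@@]1(O[Si](CC)(CC)CC)C=CC(=O)[C@@H](OC(=O)c2ccccc2)[C@@H]1O)c1ccccc1
A4 | alternative 2 | (2S,3Z)-6-(benzoyloxy)-2-(benzoyloxymethyl)-5-oxo-2-(triethylsilyloxy)hex-3-enal | O=C[C@@](O[Si](CC)(CC)CC)(COC(=O)c1ccccc1)/C=C\C(=O)COC(=O)c1ccccc1
A5 | alternative 3 | 2,4-di-O-benzyl-1-C-(benzyloxymethyl)-6,6-dichloro-3-O-(4-methoxybenzyl)-5-oxocyclohexane-1,2,3,4-tetrol | c1ccccc1COC[C@@]1(O)C(Cl)(Cl)C(=O)[C@H](OCc2ccccc2)[C@@H](OCc2ccc(OC)cc2)[C@@H]1OCc1ccccc1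
A6 | alternative 3 | acyclic 1,5-diketone precursor of A5 (1,3,5-tri-O-benzyl-7,7-dichloro-7-deoxy-4-O-(4-methoxybenzyl)hepto-2,6-diulose, D-gluco-derived) | ClC(Cl)C(=O)[C@H](OCc1ccccc1)[C@@H](OCc1ccc(OC)cc1)[C@H](OCc1ccccc1)C(=O)COCc1ccccc1
A7 | alternative 3 | D-glucose | O=C[C@H](O)[C@@H](O)[C@H](O)[C@H](O)CO
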